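# Proposed total synthesis of CNP0225459.2 (target 48) via a silicon-tethered ring-closing metathesis across O29/O33

## Structural features

Target 48 is a 36-membered macrolactone. The acyl carbon C1 and the carbinol C35 are joined through the single ester bond, and C35 carries an exocyclic (S)-hexan-2-yl group (C36–C40), so the ester oxygen sits on a secondary carbon next to a branched stereocentre. The ring is saturated and bears nine secondary hydroxyls (C5, C9, C13, C17, C21, C25, C27, C29, C33) and one methyl group (C3). With C35 and C36 there are twelve stereocentres: 3R,5R,9R,13S,17S,21R,25S,27S,29S,33S,35R,36S. Only C35/C36 are contiguous (anti). C25/C27/C29 form a 1,3,5-triol (25,27-syn, 27,29-anti), and C3/C5 (syn) and C33/C35 (anti) are 1,3-related. All other neighbours are 1,5-related through three methylenes, too far apart for substrate control. The fragile points are the lactone (translactonisation onto a free hydroxyl, above all O33) and, on the way, β-silyloxy aldehydes and δ-hydroxy esters. The real difficulty is absolute control over isolated carbinols in near-identical repeating units, and finding a place where two large pieces can be joined without an unselective coupling. The key step uses the fact that O29 and O33 flank exactly the three carbons C30–C32. One silicon atom across the two oxygens puts C31 and C32 into an eight-membered ring (Si, O29, C29, C30, C31, C32, C33, O33), so the C31–C32 bond can be made by ring-closing metathesis, and the silicon then protects both oxygens.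

## Logic of the disconnections

48 ⇒ 47. The nine Si–O bonds are put back (seven silyl ethers, one silylene over O29/O33). This leaves the lactone as the only function that must survive the last step. The forward demand is a fluoride cleavage that does not trigger acyl migration.

47 ⇒ 45 (through 46). The C1–O35 ester bond is cut because it is the only heteroatom bond of the ring. The macrocycle becomes an open chain in which O35 is the single free hydroxyl. The forward step must acylate a hindered secondary alcohol at high dilution.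

45 ⇒ 44 ⇒ 43. No skeletal bond is cut. The C1 acid goes back to the methyl ester, O35–H to its PMB ether and the C31–C32 single bond to the ring cis-alkene, which leads straight to the product of the key step. One hydrogenation has to saturate and debenzylate without alkene migration toward O33. The ester has to be cleaved without alkali hydroxide, which the dialkoxysilane might not tolerate.

43 ⇒ 42. C31=C32 is cut. It lies between two oxygens that can be tethered, and the cut divides the chain into C1–C31 and C32–C40. The forward step is an eight-membered ring closure by metathesis, in which a cis-alkene is the only possible geometry and is later erased. Both structures have been checked centre by centre against 48 and agree with it.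

42 ⇒ 41 + 28, and 41 ⇒ 39 + 40. The two Si–O bonds are cut, which separates the western homoallylic alcohol from the eastern allylic alcohol. The forward demand is sequential silylation without symmetrical bis-ethers. The more accessible alcohol 39 is therefore silylated first with excess 40, and the valuable 28 is added second as the limiting partner.

28 ⇒ 27 ⇒ 25 ⇒ 24 ⇒ 23 ⇒ 21 ⇒ 20 ⇒ 19. C29–C30, C27–C28 and C25–C26 are cut (allyl additions, each followed backwards by an alkene cleavage). This unrolls the 1,3,5-triol one carbinol at a time. Reagent control must override the weak bias of the β-silyloxy aldehydes, once syn and once anti.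

19 ⇒ 18 ⇒ … ⇒ 4. For each 1,5-unit two bonds are cut: C24–C25, C20–C21, C16–C17, C12–C13 and C8–C9 (one-carbon homologation of a terminal alkene), and C21–C22, C17–C18, C13–C14, C9–C10 and C5–C6 (allyl addition). Every cycle is the same three operations and removes one stereocentre. The remote centres exert no influence, so each addition must be fully reagent-controlled, with the enantiomer of the reagent chosen per centre.

4 ⇒ 3 ⇒ 2 ⇒ 1. Only the oxidation level at C5 changes, and the C3 stereocentre is traced to a prochiral diester. The forward demand is differentiation of two enantiotopic ester groups and a reduction that never activates the acid, so that the two termini cannot exchange.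

39 ⇒ 38 ⇒ 36 ⇒ 35 ⇒ 34. C32–C33 (vinyl addition) and C34–C35 (allyl addition) are cut, with an alkene cleavage and an ether formation in between. C33 must be set anti to C35 by chelation, and C35 anti to C36 by reagent control.

34 ⇒ 33 ⇒ 32 ⇒ 31 ⇒ 29 + 30. The C36–CH3 bond is cut (auxiliary-directed enolate methylation), which leads to a straight-chain acyl chloride. The forward demand is a face-selective alkylation and an auxiliary removal without epimerisation.

## Other disconnections considered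

Alternative 1: The cut removes C9–C10, C12–C13, C17–C18 and C20–C21 together. In the forward sense the dialdehyde A1 (C13–C17) would react at both formyl groups with a γ-boryl-substituted allyl(diisopinocampheyl)borane. The two α-substituted allylboronates so formed would then add to two molecules of aldehyde A2 to give the diene tetraol A3.
- In favour: C9–C21 of 48 has a local twofold axis through C15 (C9/C21 and C13/C17 are pairwise equivalent, and all three 1,5-pairs are anti). That is exactly what a two-directional, (E)-selective 1,5-anti sequence produces, with four C–C bonds and four stereocentres in one flask.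
- Against: A3 ends in two identical PMB ethers, whereas the two ends of 48 differ (one grows into the C1–C5 arm with the C3 methyl group, the other into the triol and the eastern part). A wasteful end differentiation is therefore built in. Two alkenes must be saturated and four hydroxyls protected before the chain can continue. The disconnection is also silent on how C26–C40 is attached, so a second strategic union is still required.
- Comparison: On structure the alternative exploits a hidden symmetry that the chosen plan ignores. On mechanism the two are equal, since both rely on isopinocampheyl groups on boron in a chair transition state. On step economy the alternative is clearly better for C9–C21 (one operation against steps 7–18). The chosen plan is better at the chain ends, where linear growth from 4 needs no differentiation, and it also supplies the fragment union.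

Alternative 2: The cuts are C1–O35 (made first, intermolecularly) and C7=C8 (made last). The forward key step is ring-closing metathesis of an open-chain diene ester, with an allyl group on C5 and a vinyl group on C9, to give the macrolactone A4 directly.
- In favour: no macrolactonisation at the hindered O35, uniform silyl protection with no tether to install or remove and no PMB ether, and the alkene geometry is irrelevant because it is hydrogenated.
- Against: the alkene lies near C1, so the alcohol partner would be a C8–C40 chain with ten stereocentres built linearly, longer than 28. Closing a 36-membered ring by metathesis has no conformational help and competes with oligomerisation. The vinyl carbinol next to a bulky silyl ether is a reluctant metathesis partner.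
- Comparison: On structure neither plan divides the chain evenly (7 + 33 carbons here, 31 + 9 in the chosen plan). On mechanism the carbene chemistry is the same, but the chosen plan closes an eight-membered ring with high effective molarity, while the alternative depends on dilution alone. On step economy after fragment assembly the alternative is better (esterification, metathesis, hydrogenation, desilylation, against tethering, metathesis, hydrogenation, ester cleavage, lactonisation, desilylation). Both are equal in needing exactly one high-dilution macrocyclisation.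

Alternative 3: The cuts are C26–C27 and C27–C28. The lithiated silyl dithiane A5 would open a western terminal epoxide (C25–C26). A 1,4-Brook shift then moves silicon onto O25 and regenerates the carbanion, which opens an eastern terminal epoxide (C28–C29) to give A6.
- In favour: three components are joined in one flask. The junction lies nearer the middle (C1–C26 and C28–C40), so the convergence is better than in the chosen plan. O25 emerges silylated and O29 free, which is what a hydroxyl-directed 1,3-anti reduction of the later C27 ketone needs.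
- Against: C27 has to be created after the coupling (dithiane hydrolysis, directed reduction, silylation). The organolithium conditions exclude a C1 ester, so C1 travels as a second PMB ether that must be told apart from the one on O35 and then oxidised twice. Two enantiopure terminal epoxides on long chains are needed.
- Comparison: On structure it uses the 1,3,5-triol rather than a 1,5-diol motif. On mechanism it is an anionic relay, against neutral carbene catalysis that tolerates the ester. On step economy the union itself is equal (one operation), but the corrections after coupling cost more than the single hydrogenation that follows the chosen key step.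

Key step: step 35

## Conventions and assumptions

- TBSO = tert-butyldimethylsilyloxy; PMBO = 4-methoxybenzyloxy. Locants C1–C40 are those of the target chain and are used for all fragments.
- l-Ipc2B(allyl) is B-allylbis(isopinocampheyl)borane made from (−)-α-pinene; d-Ipc2B(allyl) is its enantiomer from (+)-α-pinene. Both are added as preformed, salt-free pentane solutions.
- Assumption: boron, magnesium, lithium and tin alkoxides or carboxylates that are only cleaved in the work-up are not counted as separate compounds.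
- Assumption: pig liver esterase hydrolyses the pro-S ester of 1, giving the (R) half-ester 2. This is stated from memory; 2 is a known compound, and its rotation should be checked before the route continues.

## Route

Step 1
Reactants: 1 dimethyl 3-methylglutarate
Product: 2 (R)-5-methoxy-3-methyl-5-oxopentanoic acid
Conditions: pig liver esterase, phosphate buffer pH 7/MeOH (4:1), −10 °C, pH-stat (1 M NaOH); then HCl to pH 2
Reagents that add atoms: water, O
Why: Enzymatic desymmetrisation of a prochiral diester; the esterase hydrolyses the pro-S ester arm, so C3 is fixed as R at the outset.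

Step 2
Reactants: 2 (R)-5-methoxy-3-methyl-5-oxopentanoic acid
Product: 3 methyl (R)-5-hydroxy-3-methylpentanoate
Conditions: BH3·SMe2 (1.1 equiv), THF, 0 °C → rt; MeOH quench
Reagents that add atoms: none
Why: Chemoselective borane reduction of a carboxylic acid beside an ester; the acid is never turned into an acylating agent, so the termini cannot exchange through the cyclic anhydride and C3 keeps its configuration.

Step 3
Reactants: 3 methyl (R)-5-hydroxy-3-methylpentanoate
Product: 4 methyl (R)-3-methyl-5-oxopentanoate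
Conditions: TEMPO (10 mol %), PhI(OAc)2 (1.1 equiv), CH2Cl2, rt
Reagents that add atoms: none
Why: Oxoammonium (TEMPO) oxidation of the primary alcohol stops at the aldehyde under neutral conditions and should outrun δ-lactonisation.

Step 4
Reactants: 4 methyl (R)-3-methyl-5-oxopentanoate
Product: 5 methyl (3R,5R)-5-hydroxy-3-methyloct-7-enoate
Conditions: l-Ipc2B(allyl) (1.2 equiv), Et2O, −78 °C; then NaBO3·4H2O, THF/H2O, rt
Reagents that add atoms: l-Ipc2B(allyl), C=CCB([C@H]1C[C@H]2C[C@@H]([C@@H]1C)C2(C)C)[C@H]1C[C@H]2C[C@@H]([C@@H]1C)C2(C)C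
Why: Brown allylboration through a chair Zimmerman–Traxler transition state; reagent-controlled allyl transfer to the Re face sets C5 (R, 3,5-syn), and the perborate work-up is mild enough to keep the δ-hydroxy ester from lactonising.

Step 5
Reactants: 5 methyl (3R,5R)-5-hydroxy-3-methyloct-7-enoate
Product: 6 methyl (3R,5R)-5-(TBSO)-3-methyloct-7-enoate
Conditions: TBSCl, imidazole, DMF, rt
Reagents that add atoms: tert-butyldimethylsilyl chloride, CC(C)(C)[Si](C)(C)Cl
Why: Silyl ether formation; blocks O5 and removes the lactonisation pathway for good.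

Step 6
Reactants: 6 methyl (3R,5R)-5-(TBSO)-3-methyloct-7-enoate
Product: 7 methyl (3R,5R)-5-(TBSO)-3-methyl-9-oxononanoate
Conditions: Rh(acac)(CO)2 (1 mol %), BIPHEPHOS (3 mol %), CO/H2 (1:1, 5 bar), THF, 65 °C
Reagents that add atoms: carbon monoxide, [C-]#[O+]
Why: Rhodium-catalysed linear-selective hydroformylation; the wide-bite-angle diphosphite directs the formyl group to the terminal carbon, giving the C9 aldehyde and the 1,5-spacing in one step with ester and silyl ether untouched.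

Step 7
Reactants: 7 methyl (3R,5R)-5-(TBSO)-3-methyl-9-oxononanoate
Product: 8 methyl (3R,5R,9S)-5-(TBSO)-9-hydroxy-3-methyldodec-11-enoate
Conditions: l-Ipc2B(allyl), Et2O, −78 °C; then NaBO3·4H2O, THF/H2O, rt
Reagents that add atoms: l-Ipc2B(allyl), C=CCB([C@H]1C[C@H]2C[C@@H]([C@@H]1C)C2(C)C)[C@H]1C[C@H]2C[C@@H]([C@@H]1C)C2(C)C
Why: Brown allylboration, Re-face transfer under pure reagent control (C5 is too remote to matter); sets C9 as in the target (the descriptor reads S here only because the allyl group outranks the chain).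

Step 8
Reactants: 8 methyl (3R,5R,9S)-5-(TBSO)-9-hydroxy-3-methyldodec-11-enoate
Product: 9 methyl (3R,5R,9S)-5,9-bis(TBSO)-3-methyldodec-11-enoate
Conditions: TBSCl, imidazole, DMF, rt
Reagents that add atoms: tert-butyldimethylsilyl chloride, CC(C)(C)[Si](C)(C)Cl
Why: Silyl ether formation on the new secondary alcohol.

Step 9
Reactants: 9 methyl (3R,5R,9S)-5,9-bis(TBSO)-3-methyldodec-11-enoate
Product: 10 methyl (3R,5R,9S)-5,9-bis(TBSO)-3-methyl-13-oxotridecanoate
Conditions: Rh(acac)(CO)2 (1 mol %), BIPHEPHOS (3 mol %), CO/H2 (1:1, 5 bar), THF, 65 °C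
Reagents that add atoms: carbon monoxide, [C-]#[O+]
Why: Linear-selective hydroformylation as in step 6; delivers the C13 aldehyde.

Step 10
Reactants: 10 methyl (3R,5R,9S)-5,9-bis(TBSO)-3-methyl-13-oxotridecanoate
Product: 11 methyl (3R,5R,9R,13R)-5,9-bis(TBSO)-13-hydroxy-3-methylhexadec-15-enoate
Conditions: d-Ipc2B(allyl), Et2O, −78 °C; then NaBO3·4H2O, THF/H2O, rt
Reagents that add atoms: d-Ipc2B(allyl), C=CCB([C@@H]1C[C@@H]2C[C@H]([C@H]1C)C2(C)C)[C@@H]1C[C@@H]2C[C@H]([C@H]1C)C2(C)C
Why: Brown allylboration with the enantiomeric reagent; Si-face transfer sets C13 with the 9,13-anti relation of the target.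

Step 11
Reactants: 11 methyl (3R,5R,9R,13R)-5,9-bis(TBSO)-13-hydroxy-3-methylhexadec-15-enoate
Product: 12 methyl (3R,5R,9R,13R)-5,9,13-tris(TBSO)-3-methylhexadec-15-enoate
Conditions: TBSCl, imidazole, DMF, rt
Reagents that add atoms: tert-butyldimethylsilyl chloride, CC(C)(C)[Si](C)(C)Cl
Why: Silyl ether formation on the new secondary alcohol.

Step 12
Reactants: 12 methyl (3R,5R,9R,13R)-5,9,13-tris(TBSO)-3-methylhexadec-15-enoate
Product: 13 methyl (3R,5R,9R,13R)-5,9,13-tris(TBSO)-3-methyl-17-oxoheptadecanoate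
Conditions: Rh(acac)(CO)2 (1 mol %), BIPHEPHOS (3 mol %), CO/H2 (1:1, 5 bar), THF, 65 °C
Reagents that add atoms: carbon monoxide, [C-]#[O+]
Why: Linear-selective hydroformylation as in step 6; delivers the C17 aldehyde.

Step 13
Reactants: 13 methyl (3R,5R,9R,13R)-5,9,13-tris(TBSO)-3-methyl-17-oxoheptadecanoate
Product: 14 methyl (3R,5R,9R,13S,17S)-5,9,13-tris(TBSO)-17-hydroxy-3-methylicos-19-enoate
Conditions: l-Ipc2B(allyl), Et2O, −78 °C; then NaBO3·4H2O, THF/H2O, rt
Reagents that add atoms: l-Ipc2B(allyl), C=CCB([C@H]1C[C@H]2C[C@@H]([C@@H]1C)C2(C)C)[C@H]1C[C@H]2C[C@@H]([C@@H]1C)C2(C)C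
Why: Brown allylboration, Re-face transfer under reagent control; sets C17 (13,17-anti).

Step 14
Reactants: 14 methyl (3R,5R,9R,13S,17S)-5,9,13-tris(TBSO)-17-hydroxy-3-methylicos-19-enoate
Product: 15 methyl (3R,5R,9R,13R,17S)-5,9,13,17-tetrakis(TBSO)-3-methylicos-19-enoate
Conditions: TBSCl, imidazole, DMF, rt
Reagents that add atoms: tert-butyldimethylsilyl chloride, CC(C)(C)[Si](C)(C)Cl
Why: Silyl ether formation on the new secondary alcohol.

Step 15
Reactants: 15 methyl (3R,5R,9R,13R,17S)-5,9,13,17-tetrakis(TBSO)-3-methylicos-19-enoate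
Product: 16 methyl (3R,5R,9R,13R,17S)-5,9,13,17-tetrakis(TBSO)-3-methyl-21-oxohenicosanoate
Conditions: Rh(acac)(CO)2 (1 mol %), BIPHEPHOS (3 mol %), CO/H2 (1:1, 5 bar), THF, 65 °C
Reagents that add atoms: carbon monoxide, [C-]#[O+]
Why: Linear-selective hydroformylation as in step 6; delivers the C21 aldehyde.

Step 16
Reactants: 16 methyl (3R,5R,9R,13R,17S)-5,9,13,17-tetrakis(TBSO)-3-methyl-21-oxohenicosanoate
Product: 17 methyl (3R,5R,9R,13S,17R,21R)-5,9,13,17-tetrakis(TBSO)-21-hydroxy-3-methyltetracos-23-enoate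
Conditions: d-Ipc2B(allyl), Et2O, −78 °C; then NaBO3·4H2O, THF/H2O, rt
Reagents that add atoms: d-Ipc2B(allyl), C=CCB([C@@H]1C[C@@H]2C[C@H]([C@H]1C)C2(C)C)[C@@H]1C[C@@H]2C[C@H]([C@H]1C)C2(C)C
Why: Brown allylboration, Si-face transfer under reagent control; sets C21 (17,21-anti).

Step 17
Reactants: 17 methyl (3R,5R,9R,13S,17R,21R)-5,9,13,17-tetrakis(TBSO)-21-hydroxy-3-methyltetracos-23-enoate
Product: 18 methyl (3R,5R,9R,13S,17S,21R)-5,9,13,17,21-pentakis(TBSO)-3-methyltetracos-23-enoate
Conditions: TBSCl, imidazole, DMF, rt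
Reagents that add atoms: tert-butyldimethylsilyl chloride, CC(C)(C)[Si](C)(C)Cl
Why: Silyl ether formation on the new secondary alcohol.

Step 18
Reactants: 18 methyl (3R,5R,9R,13S,17S,21R)-5,9,13,17,21-pentakis(TBSO)-3-methyltetracos-23-enoate
Product: 19 methyl (3R,5R,9R,13S,17S,21R)-5,9,13,17,21-pentakis(TBSO)-3-methyl-25-oxopentacosanoate
Conditions: Rh(acac)(CO)2 (1 mol %), BIPHEPHOS (3 mol %), CO/H2 (1:1, 5 bar), THF, 65 °C
Reagents that add atoms: carbon monoxide, [C-]#[O+]
Why: Linear-selective hydroformylation as in step 6; delivers the C25 aldehyde.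

Step 19
Reactants: 19 methyl (3R,5R,9R,13S,17S,21R)-5,9,13,17,21-pentakis(TBSO)-3-methyl-25-oxopentacosanoate
Product: 20 methyl (3R,5R,9R,13S,17R,21S,25S)-5,9,13,17,21-pentakis(TBSO)-25-hydroxy-3-methyloctacos-27-enoate
Conditions: l-Ipc2B(allyl), Et2O, −78 °C; then NaBO3·4H2O, THF/H2O, rt
Reagents that add atoms: l-Ipc2B(allyl), C=CCB([C@H]1C[C@H]2C[C@@H]([C@@H]1C)C2(C)C)[C@H]1C[C@H]2C[C@@H]([C@@H]1C)C2(C)C
Why: Brown allylboration, Re-face transfer under reagent control; sets C25 (21,25-anti).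

Step 20
Reactants: 20 methyl (3R,5R,9R,13S,17R,21S,25S)-5,9,13,17,21-pentakis(TBSO)-25-hydroxy-3-methyloctacos-27-enoate
Product: 21 methyl (3R,5R,9R,13S,17S,21R,25S)-5,9,13,17,21,25-hexakis(TBSO)-3-methyloctacos-27-enoate
Conditions: TBSCl, imidazole, DMF, rt
Reagents that add atoms: tert-butyldimethylsilyl chloride, CC(C)(C)[Si](C)(C)Cl
Why: Silyl ether formation on the new secondary alcohol.

Step 21
Reactants: 21 methyl (3R,5R,9R,13S,17S,21R,25S)-5,9,13,17,21,25-hexakis(TBSO)-3-methyloctacos-27-enoate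
Product: 23 methyl (3R,5R,9R,13S,17S,21R,25S)-5,9,13,17,21,25-hexakis(TBSO)-3-methyl-27-oxoheptacosanoate, via ozonide 22 (not isolated)
Conditions: O3, CH2Cl2, −78 °C; then PPh3, −78 °C → rt
Reagents that add atoms: ozone, [O-][O+]=O
Why: Ozonolysis with reductive work-up shortens the allyl group by one carbon to the β-silyloxy aldehyde needed for the 1,3-diol; silyl ethers and the ester are inert.

Step 22
Reactants: 23 methyl (3R,5R,9R,13S,17S,21R,25S)-5,9,13,17,21,25-hexakis(TBSO)-3-methyl-27-oxoheptacosanoate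
Product: 24 methyl (3R,5R,9R,13S,17S,21R,25S,27R)-5,9,13,17,21,25-hexakis(TBSO)-27-hydroxy-3-methyltriacont-29-enoate
Conditions: l-Ipc2B(allyl), Et2O, −78 °C; then NaBO3·4H2O, THF/H2O, rt
Reagents that add atoms: l-Ipc2B(allyl), C=CCB([C@H]1C[C@H]2C[C@@H]([C@@H]1C)C2(C)C)[C@H]1C[C@H]2C[C@@H]([C@@H]1C)C2(C)C
Why: Brown allylboration, Re-face transfer; the reagent should dominate the weak bias of the β-silyloxy aldehyde and set C27 syn to C25.

Step 23
Reactants: 24 methyl (3R,5R,9R,13S,17S,21R,25S,27R)-5,9,13,17,21,25-hexakis(TBSO)-27-hydroxy-3-methyltriacont-29-enoate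
Product: 25 methyl (3R,5R,9R,13S,17S,21R,25S,27R)-5,9,13,17,21,25,27-heptakis(TBSO)-3-methyltriacont-29-enoate
Conditions: TBSCl, imidazole, DMF, rt
Reagents that add atoms: tert-butyldimethylsilyl chloride, CC(C)(C)[Si](C)(C)Cl
Why: Silyl ether formation on the new secondary alcohol.

Step 24
Reactants: 25 methyl (3R,5R,9R,13S,17S,21R,25S,27R)-5,9,13,17,21,25,27-heptakis(TBSO)-3-methyltriacont-29-enoate
Product: 27 methyl (3R,5R,9R,13S,17S,21R,25S,27S)-5,9,13,17,21,25,27-heptakis(TBSO)-3-methyl-29-oxononacosanoate, via ozonide 26 (not isolated)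
Conditions: O3, CH2Cl2, −78 °C; then PPh3, −78 °C → rt
Reagents that add atoms: ozone, [O-][O+]=O
Why: Ozonolysis with reductive work-up, as in step 21; gives the C29 aldehyde.

Step 25
Reactants: 27 methyl (3R,5R,9R,13S,17S,21R,25S,27S)-5,9,13,17,21,25,27-heptakis(TBSO)-3-methyl-29-oxononacosanoate
Product: 28 methyl (3R,5R,9R,13S,17S,21R,25S,27R,29S)-5,9,13,17,21,25,27-heptakis(TBSO)-29-hydroxy-3-methyldotriacont-31-enoate
Conditions: d-Ipc2B(allyl), Et2O, −78 °C; then NaBO3·4H2O, THF/H2O, rt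
Reagents that add atoms: d-Ipc2B(allyl), C=CCB([C@@H]1C[C@@H]2C[C@H]([C@H]1C)C2(C)C)[C@@H]1C[C@@H]2C[C@H]([C@H]1C)C2(C)C
Why: Brown allylboration, Si-face transfer under reagent control; sets C29 anti to C27 and leaves the homoallylic alcohol with the C30–C31 allyl terminus for the tether.

Step 26
Reactants: 29 (S)-4-benzyl-1,3-oxazolidin-2-one; 30 hexanoyl chloride
Product: 31 (S)-4-benzyl-3-hexanoyl-1,3-oxazolidin-2-one
Conditions: n-BuLi, THF, −78 °C; then 30, −78 → 0 °C
Reagents that add atoms: none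
Why: N-Acylation of the lithiated oxazolidinone by the acid chloride (imide formation).

Step 27
Reactants: 31 (S)-4-benzyl-3-hexanoyl-1,3-oxazolidin-2-one
Product: 32 (S)-4-benzyl-3-[(S)-2-methylhexanoyl]-1,3-oxazolidin-2-one
Conditions: NaHMDS, THF, −78 °C; then MeI, −78 °C
Reagents that add atoms: iodomethane, CI
Why: Evans alkylation; the chelated (Z)-sodium enolate is methylated on the face away from the benzyl group, which sets C36 (S).

Step 28
Reactants: 32 (S)-4-benzyl-3-[(S)-2-methylhexanoyl]-1,3-oxazolidin-2-one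
Product: 33 (S)-2-methylhexan-1-ol
Conditions: LiBH4, MeOH (1 equiv), Et2O, 0 °C
Reagents that add atoms: none
Why: Reductive removal of the auxiliary with borohydride; the α-centre is not enolised, and 29 is recovered.

Step 29
Reactants: 33 (S)-2-methylhexan-1-ol
Product: 34 (S)-2-methylhexanal
Conditions: TEMPO (10 mol %), PhI(OAc)2 (1.1 equiv), CH2Cl2, 0 °C → rt; solution used directly
Reagents that add atoms: none
Why: Oxoammonium oxidation under neutral conditions, so the α-stereocentre of the volatile aldehyde should not epimerise.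

Step 30
Reactants: 34 (S)-2-methylhexanal
Product: 35 (4R,5S)-5-methylnon-1-en-4-ol
Conditions: l-Ipc2B(allyl), Et2O, −78 °C; then NaBO3·4H2O, THF/H2O, rt
Reagents that add atoms: l-Ipc2B(allyl), C=CCB([C@H]1C[C@H]2C[C@@H]([C@@H]1C)C2(C)C)[C@H]1C[C@H]2C[C@@H]([C@@H]1C)C2(C)C
Why: Brown allylboration, Re-face transfer; the reagent overrides the small Felkin–Anh bias of an aldehyde whose α-substituents are methyl and n-butyl and sets C35 (R) anti to C36.

Step 31
Reactants: 35 (4R,5S)-5-methylnon-1-en-4-ol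
Product: 36 (4R,5S)-4-(PMBO)-5-methylnon-1-ene
Conditions: NaH, 4-methoxybenzyl chloride, Bu4NI (cat.), DMF, 0 °C → rt
Reagents that add atoms: 4-methoxybenzyl chloride, COc1ccc(CCl)cc1
Why: Williamson ether synthesis; O35 receives the one protecting group that hydrogenolysis will later remove selectively.

Step 32
Reactants: 36 (4R,5S)-4-(PMBO)-5-methylnon-1-ene
Product: 38 (3R,4S)-3-(PMBO)-4-methyloctanal, via diol 37 (not isolated)
Conditions: OsO4 (2 mol %), NaIO4 (4 equiv), 2,6-lutidine, dioxane/H2O (3:1), rt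
Reagents that add atoms: osmium tetroxide (catalytic oxygen donor, re-formed by periodate), O=[Os](=O)(=O)=O; sodium periodate, [Na+].[O-]I(=O)(=O)=O
Why: Johnson–Lemieux oxidation (dihydroxylation, then periodate glycol cleavage); preferred to ozone because the electron-rich PMB arene is ozone-sensitive.

Step 33
Reactants: 38 (3R,4S)-3-(PMBO)-4-methyloctanal
Product: 39 (3R,5R,6S)-5-(PMBO)-6-methyldec-1-en-3-ol
Conditions: MgBr2·OEt2 (2 equiv), CH2Cl2, −78 °C; then CH2=CHMgBr, −78 °C; NH4Cl quench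
Reagents that add atoms: vinylmagnesium bromide, C=C[Mg]Br
Why: Chelation-controlled Grignard addition; magnesium bridges the aldehyde and the β-PMB oxygen in a six-membered chelate and the vinyl group attacks anti to the C35 substituent, so C33 is set 1,3-anti by C35.

Step 34
Reactants: 39 (3R,5R,6S)-5-(PMBO)-6-methyldec-1-en-3-ol; 40 dichlorodiisopropylsilane; 28 methyl (3R,5R,9R,13S,17S,21R,25S,27R,29S)-5,9,13,17,21,25,27-heptakis(TBSO)-29-hydroxy-3-methyldotriacont-31-enoate
Product: 42 mixed diisopropylsilylene acetal joining O33 of 39 and O29 of 28, via chlorosilane 41 (not isolated)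
Conditions: 39 (1.3 equiv), 40 (4 equiv), imidazole, CH2Cl2, 0 °C; volatiles removed under high vacuum; then 28 (1.0 equiv), imidazole, DMAP (cat.), DMF, rt
Reagents that add atoms: none
Why: Stepwise silylation of two alcohols by a dichlorosilane; excess 40 makes only the monochloride of the cheaper alcohol, the excess is volatile, and the valuable alcohol 28 then displaces the second chloride, which excludes symmetrical bis-ethers of 28.

Step 35
Reactants: 42 mixed diisopropylsilylene acetal joining O33 of 39 and O29 of 28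
Product: 43 (31Z)-2,2-diisopropyl-1,3-dioxa-2-silacyclooct-5-ene spanning O29–C29–C30–C31=C32–C33–O33 of the full C1–C40 chain
Conditions: second-generation Grubbs catalyst (H2IMes)(PCy3)Cl2Ru=CHPh (10 mol % in two portions), toluene (2 mM), 80 °C, argon purge
Reagents that add atoms: none
Why: The ruthenium benzylidene exchanges first with the unhindered allyl terminus (new carbene at C31, styrene lost), then adds across the C32 vinyl group of the same molecule to a ruthenacyclobutane whose cycloreversion releases the ring and Ru=CH2, the net by-product being ethylene. The closest known reaction type is the temporary silicon-tethered ring-closing metathesis of mixed bis-alkoxysilanes built from an allylic and a homoallylic alcohol. The one ring formed is the eight-membered dioxasilocine (Si, O29, C29, C30, C31, C32, C33, O33), closed at C31=C32 by metathesis; a ring of this size can hold only the cis alkene. No stereocentre is created, and C29 and C33 are not touched. The selectivity needed is hetero-coupling of two terminal alkenes of similar reactivity, and it is secured by the tether, which makes the union intramolecular, with high dilution holding back dimerisation. The two isopropyl groups favour the folded conformer and shield the Si–O bonds. Esters, PMB and TBS ethers are inert to the carbene, and the molecule contains no other alkene.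

Step 36
Reactants: 43 (31Z)-dioxasilacyclooctene with PMB ether at O35
Product: 44 C35 alcohol with saturated 2,2-diisopropyl-1,3,2-dioxasilocane over O29/O33, methyl ester at C1
Conditions: H2 (1 atm), 10% Pd/C, EtOAc, rt
Reagents that add atoms: none
Why: Heterogeneous hydrogenation saturates the cis ring alkene and hydrogenolyses the benzylic C–O bond of the PMB ether in the same operation; EtOAc keeps the catalyst from acting as an acid toward the silyl groups.

Step 37
Reactants: 44 C35 alcohol with saturated dioxasilocane and methyl ester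
Product: 45 seco acid (C1 carboxylic acid, free O35–H, seven TBS ethers, O29/O33 silylene)
Conditions: Me3SnOH (8 equiv), ClCH2CH2Cl, 80 °C; then cold 0.05 M HCl wash
Reagents that add atoms: trimethyltin hydroxide, C[Sn](C)(C)O
Why: Trimethyltin hydroxide ester cleavage; neutral, tin-assisted hydroxide delivery to the unhindered methyl ester avoids alkali hydroxide, which could attack the dialkoxysilane.

Step 38
Reactants: 45 seco acid
Product: 47 protected 36-membered lactone (seven TBS ethers, O29/O33 diisopropylsilylene), via mixed anhydride 46 (not isolated)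
Conditions: 2,4,6-trichlorobenzoyl chloride, Et3N, THF, rt; then slow addition to DMAP, toluene (0.5 mM), 80 °C
Reagents that add atoms: none
Why: Yamaguchi macrolactonisation; the mixed anhydride is opened by DMAP and the acylpyridinium is captured by O35, the only free hydroxyl, under high dilution, and no stereocentre is involved.

Step 39
Reactants: 47 protected 36-membered lactone
Product: 48 (3R,5R,9R,13S,17S,21R,25S,27S,29S,33S,35R)-35-[(2S)-hexan-2-yl]-5,9,13,17,21,25,27,29,33-nonahydroxy-3-methylpentatriacontan-35-olide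
Conditions: HF·pyridine, pyridine, THF, 0 °C → rt
Reagents that add atoms: none
Why: Fluoride-mediated cleavage of all nine Si–O bonds (seven TBS ethers and the silylene) under buffered, weakly acidic conditions in which the lactone should neither open nor migrate.

## Compound list

1 | dimethyl 3-methylglutarate | COC(=O)CC(C)CC(=O)OC | starting material
2 | (R)-5-methoxy-3-methyl-5-oxopentanoic acid | OC(=O)C[C@@H](C)CC(=O)OC | intermediate
3 | methyl (R)-5-hydroxy-3-methylpentanoate | OCC[C@@H](C)CC(=O)OC | intermediate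
4 | methyl (R)-3-methyl-5-oxopentanoate | O=CC[C@@H](C)CC(=O)OC | intermediate
5 | methyl (3R,5R)-5-hydroxy-3-methyloct-7-enoate | C=CC[C@@H](O)C[C@@H](C)CC(=O)OC | intermediate
6 | methyl (3R,5R)-5-(TBSO)-3-methyloct-7-enoate | C=CC[C@@H](O[Si](C)(C)C(C)(C)C)C[C@@H](C)CC(=O)OC | intermediate
7 | methyl (3R,5R)-5-(TBSO)-3-methyl-9-oxononanoate | O=CCCC[C@@H](O[Si](C)(C)C(C)(C)C)C[C@@H](C)CC(=O)OC | intermediate
8 | methyl (3R,5R,9S)-5-(TBSO)-9-hydroxy-3-methyldodec-11-enoate | C=CC[C@@H](O)CCC[C@@H](O[Si](C)(C)C(C)(C)C)C[C@@H](C)CC(=O)OC | intermediate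
9 | methyl (3R,5R,9S)-5,9-bis(TBSO)-3-methyldodec-11-enoate | C=CC[C@@H](O[Si](C)(C)C(C)(C)C)CCC[C@@H](O[Si](C)(C)C(C)(C)C)C[C@@H](C)CC(=O)OC | intermediate
10 | methyl (3R,5R,9S)-5,9-bis(TBSO)-3-methyl-13-oxotridecanoate | O=CCCC[C@@H](O[Si](C)(C)C(C)(C)C)CCC[C@@H](O[Si](C)(C)C(C)(C)C)C[C@@H](C)CC(=O)OC | intermediate
11 | methyl (3R,5R,9R,13R)-5,9-bis(TBSO)-13-hydroxy-3-methylhexadec-15-enoate | C=CC[C@H](O)CCC[C@@H](O[Si](C)(C)C(C)(C)C)CCC[C@@H](O[Si](C)(C)C(C)(C)C)C[C@@H](C)CC(=O)OC | intermediate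
12 | methyl (3R,5R,9R,13R)-5,9,13-tris(TBSO)-3-methylhexadec-15-enoate | C=CC[C@H](O[Si](C)(C)C(C)(C)C)CCC[C@@H](O[Si](C)(C)C(C)(C)C)CCC[C@@H](O[Si](C)(C)C(C)(C)C)C[C@@H](C)CC(=O)OC | intermediate
13 | methyl (3R,5R,9R,13R)-5,9,13-tris(TBSO)-3-methyl-17-oxoheptadecanoate | O=CCCC[C@H](O[Si](C)(C)C(C)(C)C)CCC[C@@H](O[Si](C)(C)C(C)(C)C)CCC[C@@H](O[Si](C)(C)C(C)(C)C)C[C@@H](C)CC(=O)OC | intermediate
14 | methyl (3R,5R,9R,13S,17S)-5,9,13-tris(TBSO)-17-hydroxy-3-methylicos-19-enoate | C=CC[C@@H](O)CCC[C@H](O[Si](C)(C)C(C)(C)C)CCC[C@@H](O[Si](C)(C)C(C)(C)C)CCC[C@@H](O[Si](C)(C)C(C)(C)C)C[C@@H](C)CC(=O)OC | intermediate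
15 | methyl (3R,5R,9R,13R,17S)-5,9,13,17-tetrakis(TBSO)-3-methylicos-19-enoate | C=CC[C@@H](O[Si](C)(C)C(C)(C)C)CCC[C@H](O[Si](C)(C)C(C)(C)C)CCC[C@@H](O[Si](C)(C)C(C)(C)C)CCC[C@@H](O[Si](C)(C)C(C)(C)C)C[C@@H](C)CC(=O)OC | intermediate
16 | methyl (3R,5R,9R,13R,17S)-5,9,13,17-tetrakis(TBSO)-3-methyl-21-oxohenicosanoate | O=CCCC[C@@H](O[Si](C)(C)C(C)(C)C)CCC[C@H](O[Si](C)(C)C(C)(C)C)CCC[C@@H](O[Si](C)(C)C(C)(C)C)CCC[C@@H](O[Si](C)(C)C(C)(C)C)C[C@@H](C)CC(=O)OC | intermediate
17 | methyl (3R,5R,9R,13S,17R,21R)-5,9,13,17-tetrakis(TBSO)-21-hydroxy-3-methyltetracos-23-enoate | C=CC[C@H](O)CCC[C@@H](O[Si](C)(C)C(C)(C)C)CCC[C@H](O[Si](C)(C)C(C)(C)C)CCC[C@@H](O[Si](C)(C)C(C)(C)C)CCC[C@@H](O[Si](C)(C)C(C)(C)C)C[C@@H](C)CC(=O)OC | intermediate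
18 | methyl (3R,5R,9R,13S,17S,21R)-5,9,13,17,21-pentakis(TBSO)-3-methyltetracos-23-enoate | C=CC[C@H](O[Si](C)(C)C(C)(C)C)CCC[C@@H](O[Si](C)(C)C(C)(C)C)CCC[C@H](O[Si](C)(C)C(C)(C)C)CCC[C@@H](O[Si](C)(C)C(C)(C)C)CCC[C@@H](O[Si](C)(C)C(C)(C)C)C[C@@H](C)CC(=O)OC | intermediate
19 | methyl (3R,5R,9R,13S,17S,21R)-5,9,13,17,21-pentakis(TBSO)-3-methyl-25-oxopentacosanoate | O=CCCC[C@H](O[Si](C)(C)C(C)(C)C)CCC[C@@H](O[Si](C)(C)C(C)(C)C)CCC[C@H](O[Si](C)(C)C(C)(C)C)CCC[C@@H](O[Si](C)(C)C(C)(C)C)CCC[C@@H](O[Si](C)(C)C(C)(C)C)C[C@@H](C)CC(=O)OC | intermediate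
20 | methyl (3R,5R,9R,13S,17R,21S,25S)-5,9,13,17,21-pentakis(TBSO)-25-hydroxy-3-methyloctacos-27-enoate | C=CC[C@@H](O)CCC[C@H](O[Si](C)(C)C(C)(C)C)CCC[C@@H](O[Si](C)(C)C(C)(C)C)CCC[C@H](O[Si](C)(C)C(C)(C)C)CCC[C@@H](O[Si](C)(C)C(C)(C)C)CCC[C@@H](O[Si](C)(C)C(C)(C)C)C[C@@H](C)CC(=O)OC | intermediate
21 | methyl (3R,5R,9R,13S,17S,21R,25S)-5,9,13,17,21,25-hexakis(TBSO)-3-methyloctacos-27-enoate | C=CC[C@@H](O[Si](C)(C)C(C)(C)C)CCC[C@H](O[Si](C)(C)C(C)(C)C)CCC[C@@H](O[Si](C)(C)C(C)(C)C)CCC[C@H](O[Si](C)(C)C(C)(C)C)CCC[C@@H](O[Si](C)(C)C(C)(C)C)CCC[C@@H](O[Si](C)(C)C(C)(C)C)C[C@@H](C)CC(=O)OC | intermediate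
22 | ozonide (1,2,4-trioxolane at C27/C28) of 21 | C1OC(OO1)C[C@@H](O[Si](C)(C)C(C)(C)C)CCC[C@H](O[Si](C)(C)C(C)(C)C)CCC[C@@H](O[Si](C)(C)C(C)(C)C)CCC[C@H](O[Si](C)(C)C(C)(C)C)CCC[C@@H](O[Si](C)(C)C(C)(C)C)CCC[C@@H](O[Si](C)(C)C(C)(C)C)C[C@@H](C)CC(=O)OC | intermediate
23 | methyl (3R,5R,9R,13S,17S,21R,25S)-5,9,13,17,21,25-hexakis(TBSO)-3-methyl-27-oxoheptacosanoate | O=CC[C@@H](O[Si](C)(C)C(C)(C)C)CCC[C@H](O[Si](C)(C)C(C)(C)C)CCC[C@@H](O[Si](C)(C)C(C)(C)C)CCC[C@H](O[Si](C)(C)C(C)(C)C)CCC[C@@H](O[Si](C)(C)C(C)(C)C)CCC[C@@H](O[Si](C)(C)C(C)(C)C)C[C@@H](C)CC(=O)OC | intermediate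
24 | methyl (3R,5R,9R,13S,17S,21R,25S,27R)-5,9,13,17,21,25-hexakis(TBSO)-27-hydroxy-3-methyltriacont-29-enoate | C=CC[C@@H](O)C[C@@H](O[Si](C)(C)C(C)(C)C)CCC[C@H](O[Si](C)(C)C(C)(C)C)CCC[C@@H](O[Si](C)(C)C(C)(C)C)CCC[C@H](O[Si](C)(C)C(C)(C)C)CCC[C@@H](O[Si](C)(C)C(C)(C)C)CCC[C@@H](O[Si](C)(C)C(C)(C)C)C[C@@H](C)CC(=O)OC | intermediate
25 | methyl (3R,5R,9R,13S,17S,21R,25S,27R)-5,9,13,17,21,25,27-heptakis(TBSO)-3-methyltriacont-29-enoate | C=CC[C@@H](O[Si](C)(C)C(C)(C)C)C[C@@H](O[Si](C)(C)C(C)(C)C)CCC[C@H](O[Si](C)(C)C(C)(C)C)CCC[C@@H](O[Si](C)(C)C(C)(C)C)CCC[C@H](O[Si](C)(C)C(C)(C)C)CCC[C@@H](O[Si](C)(C)C(C)(C)C)CCC[C@@H](O[Si](C)(C)C(C)(C)C)C[C@@H](C)CC(=O)OC | intermediate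
26 | ozonide (1,2,4-trioxolane at C29/C30) of 25 | C1OC(OO1)C[C@@H](O[Si](C)(C)C(C)(C)C)C[C@@H](O[Si](C)(C)C(C)(C)C)CCC[C@H](O[Si](C)(C)C(C)(C)C)CCC[C@@H](O[Si](C)(C)C(C)(C)C)CCC[C@H](O[Si](C)(C)C(C)(C)C)CCC[C@@H](O[Si](C)(C)C(C)(C)C)CCC[C@@H](O[Si](C)(C)C(C)(C)C)C[C@@H](C)CC(=O)OC | intermediate
27 | methyl (3R,5R,9R,13S,17S,21R,25S,27S)-5,9,13,17,21,25,27-heptakis(TBSO)-3-methyl-29-oxononacosanoate | O=CC[C@@H](O[Si](C)(C)C(C)(C)C)C[C@@H](O[Si](C)(C)C(C)(C)C)CCC[C@H](O[Si](C)(C)C(C)(C)C)CCC[C@@H](O[Si](C)(C)C(C)(C)C)CCC[C@H](O[Si](C)(C)C(C)(C)C)CCC[C@@H](O[Si](C)(C)C(C)(C)C)CCC[C@@H](O[Si](C)(C)C(C)(C)C)C[C@@H](C)CC(=O)OC | intermediate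
28 | methyl (3R,5R,9R,13S,17S,21R,25S,27R,29S)-5,9,13,17,21,25,27-heptakis(TBSO)-29-hydroxy-3-methyldotriacont-31-enoate (western fragment) | C=CC[C@H](O)C[C@@H](O[Si](C)(C)C(C)(C)C)C[C@@H](O[Si](C)(C)C(C)(C)C)CCC[C@H](O[Si](C)(C)C(C)(C)C)CCC[C@@H](O[Si](C)(C)C(C)(C)C)CCC[C@H](O[Si](C)(C)C(C)(C)C)CCC[C@@H](O[Si](C)(C)C(C)(C)C)CCC[C@@H](O[Si](C)(C)C(C)(C)C)C[C@@H](C)CC(=O)OC | intermediate
29 | (S)-4-benzyl-1,3-oxazolidin-2-one | O=C1N[C@@H](Cc2ccccc2)CO1 | starting material
30 | hexanoyl chloride | CCCCCC(=O)Cl | starting material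
31 | (S)-4-benzyl-3-hexanoyl-1,3-oxazolidin-2-one | CCCCCC(=O)N1[C@@H](Cc2ccccc2)COC1=O | intermediate
32 | (S)-4-benzyl-3-[(S)-2-methylhexanoyl]-1,3-oxazolidin-2-one | CCCC[C@H](C)C(=O)N1[C@@H](Cc2ccccc2)COC1=O | intermediate
33 | (S)-2-methylhexan-1-ol | CCCC[C@H](C)CO | intermediate
34 | (S)-2-methylhexanal | CCCC[C@H](C)C=O | intermediate
35 | (4R,5S)-5-methylnon-1-en-4-ol | CCCC[C@H](C)[C@H](O)CC=C | intermediate
36 | (4R,5S)-4-(PMBO)-5-methylnon-1-ene | CCCC[C@H](C)[C@H](OCc1ccc(OC)cc1)CC=C | intermediate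
37 | (4R,5S)-4-(PMBO)-5-methylnonane-1,2-diol (both C2 epimers) | CCCC[C@H](C)[C@H](OCc1ccc(OC)cc1)CC(O)CO | intermediate
38 | (3R,4S)-3-(PMBO)-4-methyloctanal | CCCC[C@H](C)[C@H](OCc1ccc(OC)cc1)CC=O | intermediate
39 | (3R,5R,6S)-5-(PMBO)-6-methyldec-1-en-3-ol (eastern fragment) | CCCC[C@H](C)[C@H](OCc1ccc(OC)cc1)C[C@@H](O)C=C | intermediate
40 | dichlorodiisopropylsilane | CC(C)[Si](Cl)(Cl)C(C)C | starting material
41 | chloro(diisopropyl)silyl ether of 39 | CCCC[C@H](C)[C@H](OCc1ccc(OC)cc1)C[C@@H](O[Si](Cl)(C(C)C)C(C)C)C=C | intermediate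
42 | mixed diisopropylsilylene acetal, O33 (of 39)–Si(iPr)2–O29 (of 28); 3R,5R,9R,13S,17S,21R,25S,27S,29S,33R,35R,36S; PMB ether at O35, methyl ester at C1 | CCCC[C@H](C)[C@H](OCc1ccc(OC)cc1)C[C@@H](O[Si](C(C)C)(C(C)C)O[C@@H](CC=C)C[C@@H](O[Si](C)(C)C(C)(C)C)C[C@@H](O[Si](C)(C)C(C)(C)C)CCC[C@H](O[Si](C)(C)C(C)(C)C)CCC[C@@H](O[Si](C)(C)C(C)(C)C)CCC[C@H](O[Si](C)(C)C(C)(C)C)CCC[C@@H](O[Si](C)(C)C(C)(C)C)CCC[C@@H](O[Si](C)(C)C(C)(C)C)C[C@@H](C)CC(=O)OC)C=C | intermediate
43 | full C1–C40 chain with (31Z)-alkene inside the 2,2-diisopropyl-1,3-dioxa-2-silacyclooct-5-ene over O29/O33; PMB ether at O35, methyl ester at C1 | CCCC[C@H](C)[C@H](OCc1ccc(OC)cc1)C[C@@H]2/C=C\C[C@@H](C[C@@H](O[Si](C)(C)C(C)(C)C)C[C@@H](O[Si](C)(C)C(C)(C)C)CCC[C@H](O[Si](C)(C)C(C)(C)C)CCC[C@@H](O[Si](C)(C)C(C)(C)C)CCC[C@H](O[Si](C)(C)C(C)(C)C)CCC[C@@H](O[Si](C)(C)C(C)(C)C)CCC[C@@H](O[Si](C)(C)C(C)(C)C)C[C@@H](C)CC(=O)OC)O[Si](C(C)C)(C(C)C)O2 | intermediate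
44 | C35 alcohol with saturated 2,2-diisopropyl-1,3,2-dioxasilocane over O29/O33 (33S,35R,36S), methyl ester at C1, seven TBS ethers | CCCC[C@H](C)[C@H](O)C[C@@H]1CCC[C@@H](C[C@@H](O[Si](C)(C)C(C)(C)C)C[C@@H](O[Si](C)(C)C(C)(C)C)CCC[C@H](O[Si](C)(C)C(C)(C)C)CCC[C@@H](O[Si](C)(C)C(C)(C)C)CCC[C@H](O[Si](C)(C)C(C)(C)C)CCC[C@@H](O[Si](C)(C)C(C)(C)C)CCC[C@@H](O[Si](C)(C)C(C)(C)C)C[C@@H](C)CC(=O)OC)O[Si](C(C)C)(C(C)C)O1 | intermediate
45 | seco acid: C1 carboxylic acid, free O35–H, O29/O33 silylene, seven TBS ethers | CCCC[C@H](C)[C@H](O)C[C@@H]1CCC[C@@H](C[C@@H](O[Si](C)(C)C(C)(C)C)C[C@@H](O[Si](C)(C)C(C)(C)C)CCC[C@H](O[Si](C)(C)C(C)(C)C)CCC[C@@H](O[Si](C)(C)C(C)(C)C)CCC[C@H](O[Si](C)(C)C(C)(C)C)CCC[C@@H](O[Si](C)(C)C(C)(C)C)CCC[C@@H](O[Si](C)(C)C(C)(C)C)C[C@@H](C)CC(=O)O)O[Si](C(C)C)(C(C)C)O1 | intermediate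
46 | mixed anhydride of 45 with 2,4,6-trichlorobenzoic acid | CCCC[C@H](C)[C@H](O)C[C@@H]1CCC[C@@H](C[C@@H](O[Si](C)(C)C(C)(C)C)C[C@@H](O[Si](C)(C)C(C)(C)C)CCC[C@H](O[Si](C)(C)C(C)(C)C)CCC[C@@H](O[Si](C)(C)C(C)(C)C)CCC[C@H](O[Si](C)(C)C(C)(C)C)CCC[C@@H](O[Si](C)(C)C(C)(C)C)CCC[C@@H](O[Si](C)(C)C(C)(C)C)C[C@@H](C)CC(=O)OC(=O)c2c(Cl)cc(Cl)cc2Cl)O[Si](C(C)C)(C(C)C)O1 | intermediate
47 | protected 36-membered lactone: seven TBS ethers, O29/O33 diisopropylsilylene | CCCC[C@H](C)[C@H]1C[C@@H]2CCC[C@@H](C[C@@H](O[Si](C)(C)C(C)(C)C)C[C@@H](O[Si](C)(C)C(C)(C)C)CCC[C@H](O[Si](C)(C)C(C)(C)C)CCC[C@@H](O[Si](C)(C)C(C)(C)C)CCC[C@H](O[Si](C)(C)C(C)(C)C)CCC[C@@H](O[Si](C)(C)C(C)(C)C)CCC[C@@H](O[Si](C)(C)C(C)(C)C)C[C@@H](C)CC(=O)O1)O[Si](C(C)C)(C(C)C)O2 | intermediate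
48 | (3R,5R,9R,13S,17S,21R,25S,27S,29S,33S,35R)-35-[(2S)-hexan-2-yl]-5,9,13,17,21,25,27,29,33-nonahydroxy-3-methylpentatriacontan-35-olide | CCCC[C@H](C)[C@H]1C[C@@H](O)CCC[C@H](O)C[C@@H](O)C[C@@H](O)CCC[C@H](O)CCC[C@@H](O)CCC[C@H](O)CCC[C@@H](O)CCC[C@@H](O)C[C@@H](C)CC(=O)O1 | target

## Step count and least certain steps

Total step count: 39. Longest linear sequence: 31 steps (steps 1–25 and 34–39). The eastern branch is 8 steps (26–33).

Step 35 (key step). Most likely failure: intermolecular metathesis (dimers and oligomers), or stalling because closure of the eight-membered ring is slow relative to catalyst decay; a ruthenium hydride could also shift the allyl double bond before closure. Fallback, from 28 and 39 back to 44: untethered cross-metathesis of 28 with an excess of the slowly homodimerising allylic alcohol 39, using the second-generation Hoveyda–Grubbs catalyst (H2IMes)Cl2Ru=CH(C6H4-2-OiPr), should give the C29,C33-diol with a C31=C32 alkene F1. Diimide reduction (2-nitrobenzenesulfonylhydrazide, Et3N) gives the saturated diol F2. Diisopropylsilyl bis(triflate) with 2,6-lutidine at high dilution closes the saturated silylene with the PMB ether retained, F3. Hydrogenolysis over Pd/C then gives 44.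

Step 34. Most likely failure: hydrolysis of the chlorosilane during the solvent change, formation of the symmetrical bis-ether of 39, or incomplete silylation of the hindered β-silyloxy carbinol 28. Fallback, from 39 back to 42: chlorodiisopropylsilane and imidazole convert 39 into the hydridosilyl ether F4, which can be chromatographed. N-Bromosuccinimide turns it into the bromosilane F5 in the flask, and 28 with imidazole and DMAP then gives 42 with exact stoichiometry.

Step 33. Most likely failure: poor facial selectivity, because THF from the Grignard solution competes with the magnesium chelate. Fallback, from 38 back to 39: the addition is run as before and the C33 epimer (3S,5R,6S)-5-(PMBO)-6-methyldec-1-en-3-ol F6 is separated. A Mitsunobu reaction (4-nitrobenzoic acid, PPh3, diisopropyl azodicarboxylate) inverts it to the (3R) 4-nitrobenzoate F7, and K2CO3 in methanol releases 39.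

Step 36. Most likely failure: palladium hydride moves the C31=C32 bond toward O33 (silyl enol ether) before it is saturated, which would erase the C33 configuration; sluggish PMB hydrogenolysis or partial silyl loss are further risks. Fallback, from 43 back to 44: DDQ in CH2Cl2/pH 7 buffer removes the PMB group first to give the C35 alcohol that still holds the (31Z)-alkene, F8, and diimide (2-nitrobenzenesulfonylhydrazide, Et3N), which cannot isomerise alkenes, then saturates the ring to 44.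

Step 38. Most likely failure: intermolecular acylation (diolides, oligomers) outruns ring closure at the hindered O35, or the silylene shifts from O29 to the free O35 under the basic conditions and exposes a competing hydroxyl. Fallback, from 28 and 39 back to 48, making the ester first and closing the ring at C31=C32 without a tether:
- 28 is silylated to the octakis-TBS ester F9 and cleaved with Me3SnOH to the acid F10.
- 39 is silylated to the C33 TBS ether F11 and the PMB group removed with DDQ to the C35 alcohol F12.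
- Intermolecular Yamaguchi esterification joins them to the diene ester F13.
- Ring-closing metathesis with the second-generation Grubbs catalyst at high dilution gives the 36-membered alkene F14.
- Hydrogenation gives the nona-TBS lactone F15, and HF·pyridine gives 48.

## Further compounds

F1 | step 35 | C29,C33-diol with (31E)-alkene, PMB ether at O35, methyl ester, seven TBS ethers | CCCC[C@H](C)[C@H](OCc1ccc(OC)cc1)C[C@@H](O)/C=C/C[C@H](O)C[C@@H](O[Si](C)(C)C(C)(C)C)C[C@@H](O[Si](C)(C)C(C)(C)C)CCC[C@H](O[Si](C)(C)C(C)(C)C)CCC[C@@H](O[Si](C)(C)C(C)(C)C)CCC[C@H](O[Si](C)(C)C(C)(C)C)CCC[C@@H](O[Si](C)(C)C(C)(C)C)CCC[C@@H](O[Si](C)(C)C(C)(C)C)C[C@@H](C)CC(=O)OC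
F2 | step 35 | saturated C29,C33-diol, PMB ether at O35, methyl ester, seven TBS ethers | CCCC[C@H](C)[C@H](OCc1ccc(OC)cc1)C[C@@H](O)CCC[C@H](O)C[C@@H](O[Si](C)(C)C(C)(C)C)C[C@@H](O[Si](C)(C)C(C)(C)C)CCC[C@H](O[Si](C)(C)C(C)(C)C)CCC[C@@H](O[Si](C)(C)C(C)(C)C)CCC[C@H](O[Si](C)(C)C(C)(C)C)CCC[C@@H](O[Si](C)(C)C(C)(C)C)CCC[C@@H](O[Si](C)(C)C(C)(C)C)C[C@@H](C)CC(=O)OC
F3 | step 35 | saturated O29/O33 diisopropylsilylene with PMB ether at O35 and methyl ester | CCCC[C@H](C)[C@H](OCc1ccc(OC)cc1)C[C@@H]2CCC[C@@H](C[C@@H](O[Si](C)(C)C(C)(C)C)C[C@@H](O[Si](C)(C)C(C)(C)C)CCC[C@H](O[Si](C)(C)C(C)(C)C)CCC[C@@H](O[Si](C)(C)C(C)(C)C)CCC[C@H](O[Si](C)(C)C(C)(C)C)CCC[C@@H](O[Si](C)(C)C(C)(C)C)CCC[C@@H](O[Si](C)(C)C(C)(C)C)C[C@@H](C)CC(=O)OC)O[Si](C(C)C)(C(C)C)O2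
F4 | step 34 | diisopropyl(hydrido)silyl ether of 39 | CCCC[C@H](C)[C@H](OCc1ccc(OC)cc1)C[C@@H](O[SiH](C(C)C)C(C)C)C=C
F5 | step 34 | bromo(diisopropyl)silyl ether of 39 | CCCC[C@H](C)[C@H](OCc1ccc(OC)cc1)C[C@@H](O[Si](Br)(C(C)C)C(C)C)C=C
F6 | step 33 | (3S,5R,6S)-5-(PMBO)-6-methyldec-1-en-3-ol | CCCC[C@H](C)[C@H](OCc1ccc(OC)cc1)C[C@H](O)C=C
F7 | step 33 | (3R,5R,6S)-5-(PMBO)-6-methyldec-1-en-3-yl 4-nitrobenzoate | CCCC[C@H](C)[C@H](OCc1ccc(OC)cc1)C[C@@H](OC(=O)c1ccc(cc1)[N+](=O)[O-])C=C
F8 | step 36 | C35 alcohol with (31Z)-alkene in the O29/O33 silylene ring, methyl ester | CCCC[C@H](C)[C@H](O)C[C@@H]1/C=C\C[C@@H](C[C@@H](O[Si](C)(C)C(C)(C)C)C[C@@H](O[Si](C)(C)C(C)(C)C)CCC[C@H](O[Si](C)(C)C(C)(C)C)CCC[C@@H](O[Si](C)(C)C(C)(C)C)CCC[C@H](O[Si](C)(C)C(C)(C)C)CCC[C@@H](O[Si](C)(C)C(C)(C)C)CCC[C@@H](O[Si](C)(C)C(C)(C)C)C[C@@H](C)CC(=O)OC)O[Si](C(C)C)(C(C)C)O1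
F9 | step 38 | C29 TBS ether of 28 (octakis-TBS methyl ester) | C=CC[C@H](O[Si](C)(C)C(C)(C)C)C[C@@H](O[Si](C)(C)C(C)(C)C)C[C@@H](O[Si](C)(C)C(C)(C)C)CCC[C@H](O[Si](C)(C)C(C)(C)C)CCC[C@@H](O[Si](C)(C)C(C)(C)C)CCC[C@H](O[Si](C)(C)C(C)(C)C)CCC[C@@H](O[Si](C)(C)C(C)(C)C)CCC[C@@H](O[Si](C)(C)C(C)(C)C)C[C@@H](C)CC(=O)OC
F10 | step 38 | octakis-TBS C1–C31 carboxylic acid | C=CC[C@H](O[Si](C)(C)C(C)(C)C)C[C@@H](O[Si](C)(C)C(C)(C)C)C[C@@H](O[Si](C)(C)C(C)(C)C)CCC[C@H](O[Si](C)(C)C(C)(C)C)CCC[C@@H](O[Si](C)(C)C(C)(C)C)CCC[C@H](O[Si](C)(C)C(C)(C)C)CCC[C@@H](O[Si](C)(C)C(C)(C)C)CCC[C@@H](O[Si](C)(C)C(C)(C)C)C[C@@H](C)CC(=O)O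
F11 | step 38 | C33 TBS ether of 39 | CCCC[C@H](C)[C@H](OCc1ccc(OC)cc1)C[C@@H](O[Si](C)(C)C(C)(C)C)C=C
F12 | step 38 | (3R,5R,6S)-3-(TBSO)-6-methyldec-1-en-5-ol | CCCC[C@H](C)[C@H](O)C[C@@H](O[Si](C)(C)C(C)(C)C)C=C
F13 | step 38 | open-chain ester of F10 with O35 of F12 (nona-TBS diene) | C=CC[C@H](O[Si](C)(C)C(C)(C)C)C[C@@H](O[Si](C)(C)C(C)(C)C)C[C@@H](O[Si](C)(C)C(C)(C)C)CCC[C@H](O[Si](C)(C)C(C)(C)C)CCC[C@@H](O[Si](C)(C)C(C)(C)C)CCC[C@H](O[Si](C)(C)C(C)(C)C)CCC[C@@H](O[Si](C)(C)C(C)(C)C)CCC[C@@H](O[Si](C)(C)C(C)(C)C)C[C@@H](C)CC(=O)O[C@H](C[C@@H](O[Si](C)(C)C(C)(C)C)C=C)[C@@H](C)CCCC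
F14 | step 38 | nona-TBS 36-membered lactone with C31=C32 alkene (E/Z mixture) | CCCC[C@H](C)[C@H]1C[C@@H](O[Si](C)(C)C(C)(C)C)C=CC[C@H](O[Si](C)(C)C(C)(C)C)C[C@@H](O[Si](C)(C)C(C)(C)C)C[C@@H](O[Si](C)(C)C(C)(C)C)CCC[C@H](O[Si](C)(C)C(C)(C)C)CCC[C@@H](O[Si](C)(C)C(C)(C)C)CCC[C@H](O[Si](C)(C)C(C)(C)C)CCC[C@@H](O[Si](C)(C)C(C)(C)C)CCC[C@@H](O[Si](C)(C)C(C)(C)C)C[C@@H](C)CC(=O)O1
F15 | step 38 | nona-TBS saturated 36-membered lactone | CCCC[C@H](C)[C@H]1C[C@@H](O[Si](C)(C)C(C)(C)C)CCC[C@H](O[Si](C)(C)C(C)(C)C)C[C@@H](O[Si](C)(C)C(C)(C)C)C[C@@H](O[Si](C)(C)C(C)(C)C)CCC[C@H](O[Si](C)(C)C(C)(C)C)CCC[C@@H](O[Si](C)(C)C(C)(C)C)CCC[C@H](O[Si](C)(C)C(C)(C)C)CCC[C@@H](O[Si](C)(C)C(C)(C)C)CCC[C@@H](O[Si](C)(C)C(C)(C)C)C[C@@H](C)CC(=O)O1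
A1 | alternative 1 | glutaraldehyde (C13–C17 hub) | O=CCCCC=O
A2 | alternative 1 | 5-(4-methoxybenzyloxy)pentanal | COc1ccc(COCCCCC=O)cc1
A3 | alternative 1 | C2-symmetric C5–C25 diene tetraol (carbinols at C9, C13, C17, C21) | COc1ccc(cc1)COCCCC[C@H](O)C/C=C/[C@@H](O)CCC[C@H](O)/C=C/C[C@@H](O)CCCCOCc2ccc(OC)cc2
A4 | alternative 2 | nona-TBS 36-membered lactone with (E)-C7=C8 alkene | CCCC[C@H](C)[C@H]1C[C@@H](O[Si](C)(C)C(C)(C)C)CCC[C@H](O[Si](C)(C)C(C)(C)C)C[C@@H](O[Si](C)(C)C(C)(C)C)C[C@@H](O[Si](C)(C)C(C)(C)C)CCC[C@H](O[Si](C)(C)C(C)(C)C)CCC[C@@H](O[Si](C)(C)C(C)(C)C)CCC[C@H](O[Si](C)(C)C(C)(C)C)CCC[C@@H](O[Si](C)(C)C(C)(C)C)/C=C/C[C@@H](O[Si](C)(C)C(C)(C)C)C[C@@H](C)CC(=O)O1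
A5 | alternative 3 | 2-(tert-butyldimethylsilyl)-1,3-dithiane | CC(C)(C)[Si](C)(C)C1SCCCS1
A6 | alternative 3 | C1–C40 chain with C27 dithiane, O25 TBS ether, free O29–H, PMB ethers at O1 and O35 | CCCC[C@H](C)[C@H](OCc1ccc(OC)cc1)C[C@@H](O[Si](C)(C)C(C)(C)C)CCC[C@H](O)CC2(SCCCS2)C[C@@H](O[Si](C)(C)C(C)(C)C)CCC[C@H](O[Si](C)(C)C(C)(C)C)CCC[C@@H](O[Si](C)(C)C(C)(C)C)CCC[C@H](O[Si](C)(C)C(C)(C)C)CCC[C@@H](O[Si](C)(C)C(C)(C)C)CCC[C@@H](O[Si](C)(C)C(C)(C)C)C[C@@H](C)CCOCc3ccc(OC)cc3
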